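## Structural features

The target (36) is a chain of five benzene rings, A to E, joined only by four diaryl ether oxygens: ring A C1–O–ring B C1, ring B C2–O–ring C C1, ring C C4–O–ring D C1 and ring D C6–O–ring E C1. It has thirteen phenolic hydroxyls and no stereocentre, so no neighbouring stereocentres have to be controlled; the problem is one of regiochemistry. Ring A is 2,4,6-trihydroxyphenyl; ring B has its two ether links on adjacent carbons (C1, C2) and hydroxyls at C3 and C5; ring C is 3,5-dihydroxylated between para ether links; ring D bears five contiguous oxygens (C1, C6, C5, C4, C3); ring E is 3,4,5-trihydroxyphenyl. The free polyphenol, above all the pentaoxygenated ring D and the para-dioxygenated rings B and C, is oxidised readily to quinones in air and base, whereas the diaryl ether bonds are robust. All hydroxyls are therefore carried as benzyl ethers to the last step. The real difficulty is steric and positional: the A–B and C–D ethers each have three ortho substituents, the B–C and D–E ethers two, and seventeen oxygens must be placed and told apart. The key step exploits ring B, which has para-related oxygens at C2 and C5, hydrogens at C4 and C6, and the ring A aryloxy group at C1 next to C2. A carbene/alkyne/CO benzannulation gives exactly this pattern when C5 is the carbene carbon, C4 and C3 its vinyl group, C2 a carbonyl ligand, and C1 and C6 an aryl ethynyl ether.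

## Logic of the disconnections

36 from 35: the thirteen O–benzyl bonds are cut last. The free polyphenol is too oxidation-prone to carry through any coupling, and one neutral hydrogenolysis releases every hydroxyl at once. This demands that every protecting group be a benzyl ether, including the one on ring B C5, which fixes the alkoxy group chosen for 9.

35 from 21 and 34: the bond between the ether oxygen on ring B C2 and ring C C1 is cut. This divides the pentamer two rings against three, and the halide carbon of 34 has two ortho hydrogens, so all the crowding lies on the phenol side, the arrangement that copper-mediated ether synthesis tolerates best. The forward step needs 21 to have this hydroxyl alone free and 34 to keep a bromide through its own assembly.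

21 from 9 and 19: ring B is opened at C1–C2, C2–C3 and C5–C6. Ring B is unsymmetrical and tetraoxygenated, and its A–B ether is the most hindered in the molecule. The cut reduces ring B to a three-carbon carbene ligand, one carbonyl ligand and a two-carbon alkyne, with the ring A oxygen already on the alkyne, so no aryl C–O coupling is needed at that position. The forward step must insert the alkyne with its aryloxy carbon next to the carbonyl-derived carbon and must take up CO before ring closure.

9 from 7, 5, 1 and 2: the C3–O bond is cut (conjugate addition of the alcohol to an alkynylcarbene), then the O–benzyl link at the carbene carbon (acylation and alcohol exchange on an acylchromate), then the bond between the carbene carbon and the alkyne (acetylide addition to a carbonyl ligand of 1). The silyl group of 2 makes the alkynylcarbene stable enough to isolate and must be lost when the alcohol adds.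

19 from 16, 13 and 14: the O–C(sp) bond is traced to a dichlorovinyl ether, and this to the phenol and the two-carbon chloroalkene. The demand is a double dehydrochlorination with butyllithium that the benzyl ethers survive.

13 from 11 and 10: the phenolic C–O bond of ring A is traced to a formyl group (aryl migration to oxygen), and the benzyl ethers to the free triol. The aldehyde tames the phloroglucinol ring during benzylation and then supplies the oxygen.

34 from 33 and 28: the bond between the oxygen on ring D C6 and ring E C1 is cut. The phenol is hindered but the iodide is not, and the forward coupling must leave the ring C bromide alone.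

33 from 31, and 31 from 25 and 30: the ring D C6 hydroxyl is traced to a formyl group, and the bond between the oxygen on ring C C4 and ring D C1 is cut. One formyl group thus serves twice, first activating the neighbouring iodide for coupling with a hindered phenol, then becoming the C6 oxygen. The iodide of 30 must react in preference to the bromide of 25.

30 from 28, 27 and 26, and 25 from 23 and 22: the formyl carbon of ring D is removed (electrophilic formylation at the only type of free position), and benzyl ethers are exchanged for the methyl ethers of a commercial iodide. Ring C is traced through a formyl-to-hydroxyl oxidation to a difluoroaldehyde whose two C–F bonds become C–O bonds. Rings D and E come from the same iodide 28.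

## Other disconnections considered

Alternative 1: The cut is at the C–O bonds of the hydroxyls on ring A C4 and ring B C5, which are traced back to C–H bonds of the undecamethyl ether A1. In the forward step A1 would be borylated with [Ir(OMe)(cod)]2, 4,4'-di-tert-butyl-2,2'-bipyridine and bis(pinacolato)diboron, and the two boronates oxidised in the same pot with KHSO5 to give A2; BBr3 would then remove eleven methyl ethers.
- In its favour: every other C–H bond of A1 lies next to an oxygen substituent, so steric control should direct boron to exactly these two positions, and rings A and B of the precursor are simpler by one oxygen each.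
- Against it: the step forms no ring and none of the four ether bonds, so the A–B ether with three ortho substituents must still be made by coupling. Methyl protection is forced, because benzyl C–H bonds would be borylated, and the end game becomes a Lewis-acid cleavage of eleven ethers on an oxidation-prone polyphenol. Both borylations must also go to completion on one molecule.
- Comparison: on structure the chosen plan gains more, since its key step builds a ring and places the hardest ether. On mechanism the steric selectivity of the borylation is at least as predictable as the alkyne insertion, and it uses a catalytic metal where the chosen plan uses stoichiometric chromium; on both points the alternative is the better. On step economy the single operation for two hydroxyls is offset by the harsher deprotection.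

Alternative 2: The cut opens ring C at C2–C3 and C1–C6 (and C3–C4), so that ring C is made from the cyclobutenone A3, which carries rings D and E on its 4-aryloxy oxygen, and the ethynyl ether A4, which carries rings A and B. Heating the two should open A3 to a vinylketene, which adds to A4; a second four-electron ring opening and a 6π closure would give the phenol A5.
- In its favour: it is the most convergent plan, and both crowded ethers on ring C arise without any aryl C–O coupling. It uses no metal, and ynol ethers are well-established partners in this benzannulation, so on precedent for the alkyne class it is at least the equal of the chosen step.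
- Against it: A4 is the ethynyl ether of 21, so ring B and the A–B ether must be made first, and the alternative complements the chosen key step without replacing it. A3 is an unusual, sensitive cyclobutenone that needs its own multi-step synthesis. A5 carries a silyl ether that adds a deprotection, and A4 must survive a higher temperature than 19 does.
- Comparison: for the C–D ether the alternative is the better, because the chosen plan relies on a hindered copper coupling (step 14). For the A–B ether it offers nothing. In total it would lengthen the route.

Alternative 3: The cut is at ring D C6–C1; ring D is made from the squarate-derived cyclobutenone A6, whose alkenyl group already carries ring C through a vinyl ether oxygen. Thermolysis should open the four-membered ring with the alkoxy group turning outward, and the dienylketene would close to the phenol A7, whose only free hydroxyl is at ring D C6.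
- In its favour: ring D, the most substituted ring, is assembled with all five oxygens in place and differentiated, with the free hydroxyl exactly where ring E must be attached. The C–D ether is brought in as a vinyl ether, and the cascade is metal-free and well understood.
- Against it: ring C of A7 ends in a silyl-protected oxygen at C1, a phenol nucleophile, whereas the B–C ether is best made by arylating the hindered ring B C2 hydroxyl, which is what the chosen key step provides. The two plans therefore clash in polarity unless ring C is given a different handle. Three classes of protecting group (benzyl, methoxymethyl, silyl) add deprotection steps, and rings A and B are not addressed.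
- Comparison: for ring D and the C–D ether the alternative is the better, and in mechanistic predictability it is the equal. The chosen plan reaches the same fragment by formylation, oxidation and two couplings (steps 13 to 16), with one protecting group class and a one-step end game.

Key step: step 8

Remarks on the chemistry:
- The atom mapping of the benzannulation (carbene carbon to ring B C5, vinyl carbons to C4 and C3, carbonyl ligand to C2, alkyne carbons to C6 and C1) reproduces ring B of the target and needed no correction.
- The oxygen on the carbene carbon is carried as a benzyl ether, not a methyl ether, so that ring B C5 is unmasked in the same hydrogenolysis as the other twelve hydroxyls and no Lewis-acid demethylation of the free polyphenol is needed. The bonds formed and the ring closed in step 8 are unchanged.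
- The silyl group of the alkynylcarbene is assumed to be removed by the alkoxide catalyst during the alcohol addition (step 3).

## Route

Step 1
Reactants: 1 chromium hexacarbonyl; 2 trimethylsilylacetylene
Product: 5 tetramethylammonium pentacarbonyl[1-oxido-3-(trimethylsilyl)prop-2-yn-1-ylidene]chromate, via lithium trimethylsilylacetylide 3 (not isolated), via lithium acylchromate 4 (not isolated)
Conditions: n-BuLi, THF, −78 °C; Cr(CO)6, −78 to 0 °C; then Me4NBr, H2O, 0 °C
Reagents that add atoms: tetramethylammonium bromide, C[N+](C)(C)C.[Br-]
Why: First half of a Fischer carbene synthesis: the acetylide adds to a carbonyl ligand of 1 to give the acylchromate, which is collected as its stable tetramethylammonium salt.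

Step 2
Reactants: 5 tetramethylammonium pentacarbonyl[1-oxido-3-(trimethylsilyl)prop-2-yn-1-ylidene]chromate
Product: 7 pentacarbonyl[1-(benzyloxy)-3-(trimethylsilyl)prop-2-yn-1-ylidene]chromium, via acetoxycarbene complex 6 (not isolated)
Conditions: AcBr, CH2Cl2, −40 °C; then BnOH, −40 to 0 °C
Reagents that add atoms: benzyl alcohol, OCc1ccccc1
Why: O-Acylation of the acylchromate gives a highly electrophilic acyloxycarbene, and addition–elimination of benzyl alcohol at the carbene carbon installs the benzyloxy group; this acyl bromide/alcohol exchange is the usual way to alkoxycarbene complexes that alkylating agents do not reach.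

Step 3
Reactants: 7 pentacarbonyl[1-(benzyloxy)-3-(trimethylsilyl)prop-2-yn-1-ylidene]chromium
Product: 9 pentacarbonyl[(E)-1,3-bis(benzyloxy)prop-2-en-1-ylidene]chromium, via ethynylcarbene complex 8 (not isolated)
Conditions: BnOH (3 equiv), BnONa (10 mol%), THF, −20 °C to rt
Reagents that add atoms: benzyl alcohol, OCc1ccccc1
Why: Alkoxide-catalysed conjugate (oxa-Michael) addition of an alcohol to an alkynyl(alkoxy)carbene complex; the alkoxide first removes the silyl group from the strongly activated alkyne and the terminal ethynyl complex 8 is trapped at once. Exchange at the carbene carbon is degenerate because both alkoxy groups are benzyloxy, and the equilibrating conditions should favour the E isomer of this push–pull alkene.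

Step 4
Reactants: 10 2,4,6-trihydroxybenzaldehyde
Product: 11 2,4,6-tris(benzyloxy)benzaldehyde
Conditions: BnBr (3.5 equiv), K2CO3, DMF, 60 °C
Reagents that add atoms: benzyl bromide, BrCc1ccccc1
Why: Williamson etherification of the three phenolic hydroxyls; the electron-withdrawing formyl group should hold back C-benzylation of the phloroglucinol ring.

Step 5
Reactants: 11 2,4,6-tris(benzyloxy)benzaldehyde
Product: 13 2,4,6-tris(benzyloxy)phenol, via 2,4,6-tris(benzyloxy)phenyl formate 12 (not isolated)
Conditions: mCPBA, CH2Cl2, 0 °C to rt; then K2CO3 (cat.), MeOH, rt, argon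
Reagents that add atoms: 3-chloroperoxybenzoic acid, OOC(=O)c1cccc(Cl)c1
Why: Dakin oxidation run as a Baeyer–Villiger reaction: the electron-rich aryl group migrates to oxygen to give formate 12, which mild methanolysis cleaves; air is excluded because the phenol is easily oxidised.

Step 6
Reactants: 13 2,4,6-tris(benzyloxy)phenol; 14 trichloroethylene
Product: 16 1,3,5-tris(benzyloxy)-2-{[(E)-1,2-dichloroethenyl]oxy}benzene, via dichloroacetylene 15 (not isolated)
Conditions: K2CO3, DMF, 70 °C
Reagents that add atoms: none
Why: Base-induced loss of HCl from 14 gives dichloroacetylene, to which the phenoxide adds anti to give the E-dichlorovinyl ether; this is the established first stage of ynol ether synthesis from trichloroethylene.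

Step 7
Reactants: 16 1,3,5-tris(benzyloxy)-2-{[(E)-1,2-dichloroethenyl]oxy}benzene
Product: 19 ethynyl 2,4,6-tris(benzyloxy)phenyl ether, via chloroethynyl aryl ether 17 (not isolated), via lithium aryloxyacetylide 18 (not isolated)
Conditions: n-BuLi (2.3 equiv), THF, −78 to −40 °C; then MeOH, −78 °C
Reagents that add atoms: none
Why: Deprotonation and loss of LiCl give the chloroalkyne, chlorine–lithium exchange with the second equivalent gives the acetylide, and protonation at low temperature gives the terminal ynol ether; at −78 °C the benzyl ethers should not be metalated. The product is used promptly.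

Step 8
Reactants: 9 pentacarbonyl[(E)-1,3-bis(benzyloxy)prop-2-en-1-ylidene]chromium; 19 ethynyl 2,4,6-tris(benzyloxy)phenyl ether
Product: 21 2,4-bis(benzyloxy)-6-[2,4,6-tris(benzyloxy)phenoxy]phenol, via tricarbonylchromium arene complex 20 (not isolated)
Conditions: THF (0.05 M), 50 °C, argon; then air, MeCN, rt
Reagents that add atoms: none
Why: Dötz benzannulation: thermal loss of one CO from 9 opens a site for 19, which inserts into the Cr=C bond with its unsubstituted carbon bonding to the carbene carbon (C5–C6), so that chromium moves to the aryloxy-bearing carbon. Insertion of CO at that carbon gives a vinylketene complex (C1–C2), and ring B is closed by a 6π electrocyclisation of this dienylketene onto the benzyloxy-bearing vinyl carbon (C2–C3); enolisation of the cyclohexadienone gives the phenol as its Cr(CO)3 complex 20, which air releases as 21. The closest known reaction type is the benzannulation of alkenyl(alkoxy)carbene complexes of chromium with terminal alkynes; alkoxyalkynes have been used only rarely as partners. No stereocentre is formed. The step needs one regiochemical outcome, the aryloxy carbon next to the new phenol carbon: a terminal alkyne places its substituted carbon there for steric reasons, and the polarisation of the ynol ether (nucleophilic CH terminus, electrophilic carbene carbon) points the same way. It also needs CO insertion to win over closure to a five-membered ring, which chromium, an alkoxycarbene, THF and a moderate temperature favour. The product is differentiated as required, since the hindered C2 hydroxyl is the only free one.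

Step 9
Reactants: 22 4-bromo-2,6-difluorobenzaldehyde
Product: 23 4-bromo-2,6-bis(benzyloxy)benzaldehyde
Conditions: BnONa (2.3 equiv, 1.0 M in BnOH), THF, 0 to 50 °C
Reagents that add atoms: sodium benzyloxide, [Na+].[O-]Cc1ccccc1
Why: Nucleophilic aromatic substitution: both fluorides are ortho to the formyl group and are far better leaving groups than the bromide, which is kept as the later coupling handle.

Step 10
Reactants: 23 4-bromo-2,6-bis(benzyloxy)benzaldehyde
Product: 25 4-bromo-2,6-bis(benzyloxy)phenol, via 4-bromo-2,6-bis(benzyloxy)phenyl formate 24 (not isolated)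
Conditions: mCPBA, CH2Cl2, 0 °C to rt; then K2CO3 (cat.), MeOH, rt, argon
Reagents that add atoms: 3-chloroperoxybenzoic acid, OOC(=O)c1cccc(Cl)c1
Why: Dakin oxidation as in step 5; the two ortho benzyloxy groups make the aryl group the migrating one.

Step 11
Reactants: 26 5-iodo-1,2,3-trimethoxybenzene
Product: 27 5-iodobenzene-1,2,3-triol
Conditions: BBr3 (3.5 equiv), CH2Cl2, −78 °C to rt; then H2O
Reagents that add atoms: none
Why: Lewis-acid cleavage of aryl methyl ethers by BBr3; the aryl iodide is inert.

Step 12
Reactants: 27 5-iodobenzene-1,2,3-triol
Product: 28 5-iodo-1,2,3-tris(benzyloxy)benzene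
Conditions: BnBr (3.5 equiv), K2CO3, DMF, 60 °C, argon
Reagents that add atoms: benzyl bromide, BrCc1ccccc1
Why: Williamson etherification, run under argon so that the pyrogallol is not oxidised; the product serves both as ring E and as the precursor of ring D.

Step 13
Reactants: 28 5-iodo-1,2,3-tris(benzyloxy)benzene
Product: 30 2,3,4-tris(benzyloxy)-6-iodobenzaldehyde, via aryliminium dichlorophosphate 29 (not isolated)
Conditions: POCl3, DMF, 0 °C then 80 °C; then H2O, 0 °C to rt
Reagents that add atoms: N,N-dimethylformamide, CN(C)C=O; water, O
Why: Vilsmeier–Haack formylation: the two free ring positions are equivalent, each ortho to one and para to another benzyloxy group, so the regiochemistry is unambiguous; benzyl ethers and the iodide should tolerate the conditions.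

Step 14
Reactants: 25 4-bromo-2,6-bis(benzyloxy)phenol; 30 2,3,4-tris(benzyloxy)-6-iodobenzaldehyde
Product: 31 2,3,4-tris(benzyloxy)-6-[4-bromo-2,6-bis(benzyloxy)phenoxy]benzaldehyde
Conditions: CuI (10 mol%), picolinic acid (20 mol%), K3PO4, DMSO, 80 °C
Reagents that add atoms: none
Why: Ullmann-type diaryl ether synthesis: the iodide of 30 is activated by the ortho formyl group, whereas the bromide of 25 lies para to the phenoxide oxygen and is deactivated, so the hindered phenoxide should couple at the iodide only.

Step 15
Reactants: 31 2,3,4-tris(benzyloxy)-6-[4-bromo-2,6-bis(benzyloxy)phenoxy]benzaldehyde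
Product: 33 2,3,4-tris(benzyloxy)-6-[4-bromo-2,6-bis(benzyloxy)phenoxy]phenol, via aryl formate 32 (not isolated)
Conditions: mCPBA, CH2Cl2, 0 °C to rt; then K2CO3 (cat.), MeOH, rt, argon
Reagents that add atoms: 3-chloroperoxybenzoic acid, OOC(=O)c1cccc(Cl)c1
Why: Dakin oxidation: the formyl group that activated the coupling, flanked by two oxygen substituents, becomes the ring D C6 hydroxyl; the pentaoxygenated phenol is handled under argon.

Step 16
Reactants: 33 2,3,4-tris(benzyloxy)-6-[4-bromo-2,6-bis(benzyloxy)phenoxy]phenol; 28 5-iodo-1,2,3-tris(benzyloxy)benzene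
Product: 34 1,3-bis(benzyloxy)-5-bromo-2-{3,4,5-tris(benzyloxy)-2-[3,4,5-tris(benzyloxy)phenoxy]phenoxy}benzene
Conditions: CuI (10 mol%), picolinic acid (20 mol%), K3PO4, DMSO, 90 °C, degassed
Reagents that add atoms: none
Why: Ullmann-type coupling of a hindered phenol with an unhindered aryl iodide; under copper catalysis aryl iodides react well before aryl bromides, which should leave the ring C bromide untouched.

Step 17
Reactants: 21 2,4-bis(benzyloxy)-6-[2,4,6-tris(benzyloxy)phenoxy]phenol; 34 1,3-bis(benzyloxy)-5-bromo-2-{3,4,5-tris(benzyloxy)-2-[3,4,5-tris(benzyloxy)phenoxy]phenoxy}benzene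
Product: 35 tridecabenzyl ether of 36 (all thirteen hydroxyls of the pentamer as benzyl ethers)
Conditions: CuI (20 mol%), picolinic acid (40 mol%), K3PO4, DMSO, 100 °C, degassed
Reagents that add atoms: none
Why: Ullmann-type diaryl ether synthesis joining the two halves: the bromide carbon of 34 has two ortho hydrogens, the picolinic acid ligand is suited to 2,6-disubstituted phenols, and the only free hydroxyl of 21 is the one to be arylated.

Step 18
Reactants: 35 tridecabenzyl ether of 36
Product: 36 2-[2-(4-{3,4,5-trihydroxy-2-[3,4,5-trihydroxyphenoxy]phenoxy}-3,5-dihydroxyphenoxy)-3,5-dihydroxyphenoxy]benzene-1,3,5-triol (CNP0243665.0)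
Conditions: H2 (1 atm), 10% Pd/C, THF–MeOH, rt; filtered and concentrated under argon
Reagents that add atoms: none
Why: Hydrogenolysis of all thirteen benzyl ethers over palladium under neutral conditions; diaryl ethers are not cleaved, and working under argon keeps the polyphenol from oxidising.

## Compound list

1 | chromium hexacarbonyl | O=C=[Cr](=C=O)(=C=O)(=C=O)(=C=O)=C=O | starting material
2 | trimethylsilylacetylene | C#C[Si](C)(C)C | starting material
3 | lithium trimethylsilylacetylide (formed and used in the flask) | [Li+].[C-]#C[Si](C)(C)C | intermediate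
4 | lithium pentacarbonyl[1-oxido-3-(trimethylsilyl)prop-2-yn-1-ylidene]chromate (formed and used in the flask) | [Li+].[O-]C(C#C[Si](C)(C)C)=[Cr](=C=O)(=C=O)(=C=O)(=C=O)=C=O | intermediate
5 | tetramethylammonium pentacarbonyl[1-oxido-3-(trimethylsilyl)prop-2-yn-1-ylidene]chromate | C[N+](C)(C)C.[O-]C(C#C[Si](C)(C)C)=[Cr](=C=O)(=C=O)(=C=O)(=C=O)=C=O | intermediate
6 | pentacarbonyl[1-acetoxy-3-(trimethylsilyl)prop-2-yn-1-ylidene]chromium (formed and used in the flask) | CC(=O)OC(C#C[Si](C)(C)C)=[Cr](=C=O)(=C=O)(=C=O)(=C=O)=C=O | intermediate
7 | pentacarbonyl[1-(benzyloxy)-3-(trimethylsilyl)prop-2-yn-1-ylidene]chromium | C[Si](C)(C)C#CC(OCc1ccccc1)=[Cr](=C=O)(=C=O)(=C=O)(=C=O)=C=O | intermediate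
8 | pentacarbonyl[1-(benzyloxy)prop-2-yn-1-ylidene]chromium (formed and used in the flask) | C#CC(OCc1ccccc1)=[Cr](=C=O)(=C=O)(=C=O)(=C=O)=C=O | intermediate
9 | pentacarbonyl[(E)-1,3-bis(benzyloxy)prop-2-en-1-ylidene]chromium | c1ccccc1COC(/C=C/OCc1ccccc1)=[Cr](=C=O)(=C=O)(=C=O)(=C=O)=C=O | intermediate
10 | 2,4,6-trihydroxybenzaldehyde | O=Cc1c(O)cc(O)cc1O | starting material
11 | 2,4,6-tris(benzyloxy)benzaldehyde | O=Cc1c(OCc2ccccc2)cc(OCc2ccccc2)cc1OCc1ccccc1 | intermediate
12 | 2,4,6-tris(benzyloxy)phenyl formate (formed and used in the flask) | O=COc1c(OCc2ccccc2)cc(OCc2ccccc2)cc1OCc1ccccc1 | intermediate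
13 | 2,4,6-tris(benzyloxy)phenol | Oc1c(OCc2ccccc2)cc(OCc2ccccc2)cc1OCc1ccccc1 | intermediate
14 | trichloroethylene | ClC=C(Cl)Cl | starting material
15 | dichloroacetylene (formed and used in the flask) | ClC#CCl | intermediate
16 | 1,3,5-tris(benzyloxy)-2-{[(E)-1,2-dichloroethenyl]oxy}benzene | Cl/C=C(/Cl)Oc1c(OCc2ccccc2)cc(OCc2ccccc2)cc1OCc1ccccc1 | intermediate
17 | chloroethynyl 2,4,6-tris(benzyloxy)phenyl ether (formed and used in the flask) | ClC#COc1c(OCc2ccccc2)cc(OCc2ccccc2)cc1OCc1ccccc1 | intermediate
18 | lithium [2,4,6-tris(benzyloxy)phenoxy]acetylide (formed and used in the flask) | [Li+].[C-]#COc1c(OCc2ccccc2)cc(OCc2ccccc2)cc1OCc1ccccc1 | intermediate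
19 | ethynyl 2,4,6-tris(benzyloxy)phenyl ether | C#COc1c(OCc2ccccc2)cc(OCc2ccccc2)cc1OCc1ccccc1 | intermediate
20 | tricarbonyl(η6-arene)chromium complex of 21, metal on ring B, written as two parts (formed and used in the flask) | Oc1c(OCc2ccccc2)cc(OCc2ccccc2)cc1Oc1c(OCc2ccccc2)cc(OCc2ccccc2)cc1OCc1ccccc1.O=C=[Cr](=C=O)=C=O | intermediate
21 | 2,4-bis(benzyloxy)-6-[2,4,6-tris(benzyloxy)phenoxy]phenol (AB phenol) | Oc1c(OCc2ccccc2)cc(OCc2ccccc2)cc1Oc1c(OCc2ccccc2)cc(OCc2ccccc2)cc1OCc1ccccc1 | intermediate
22 | 4-bromo-2,6-difluorobenzaldehyde | O=Cc1c(F)cc(Br)cc1F | starting material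
23 | 4-bromo-2,6-bis(benzyloxy)benzaldehyde | O=Cc1c(OCc2ccccc2)cc(Br)cc1OCc1ccccc1 | intermediate
24 | 4-bromo-2,6-bis(benzyloxy)phenyl formate (formed and used in the flask) | O=COc1c(OCc2ccccc2)cc(Br)cc1OCc1ccccc1 | intermediate
25 | 4-bromo-2,6-bis(benzyloxy)phenol | Oc1c(OCc2ccccc2)cc(Br)cc1OCc1ccccc1 | intermediate
26 | 5-iodo-1,2,3-trimethoxybenzene | COc1cc(I)cc(OC)c1OC | starting material
27 | 5-iodobenzene-1,2,3-triol | Oc1cc(I)cc(O)c1O | intermediate
28 | 5-iodo-1,2,3-tris(benzyloxy)benzene | Ic1cc(OCc2ccccc2)c(OCc2ccccc2)c(OCc2ccccc2)c1 | intermediate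
29 | N-{[2,3,4-tris(benzyloxy)-6-iodophenyl]methylidene}-N-methylmethanaminium dichlorophosphate (formed and used in the flask) | C[N+](C)=Cc1c(I)cc(OCc2ccccc2)c(OCc2ccccc2)c1OCc1ccccc1.[O-]P(=O)(Cl)Cl | intermediate
30 | 2,3,4-tris(benzyloxy)-6-iodobenzaldehyde | O=Cc1c(I)cc(OCc2ccccc2)c(OCc2ccccc2)c1OCc1ccccc1 | intermediate
31 | 2,3,4-tris(benzyloxy)-6-[4-bromo-2,6-bis(benzyloxy)phenoxy]benzaldehyde | O=Cc1c(Oc2c(OCc3ccccc3)cc(Br)cc2OCc2ccccc2)cc(OCc2ccccc2)c(OCc2ccccc2)c1OCc1ccccc1 | intermediate
32 | 2,3,4-tris(benzyloxy)-6-[4-bromo-2,6-bis(benzyloxy)phenoxy]phenyl formate (formed and used in the flask) | O=COc1c(Oc2c(OCc3ccccc3)cc(Br)cc2OCc2ccccc2)cc(OCc2ccccc2)c(OCc2ccccc2)c1OCc1ccccc1 | intermediate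
33 | 2,3,4-tris(benzyloxy)-6-[4-bromo-2,6-bis(benzyloxy)phenoxy]phenol | Oc1c(Oc2c(OCc3ccccc3)cc(Br)cc2OCc2ccccc2)cc(OCc2ccccc2)c(OCc2ccccc2)c1OCc1ccccc1 | intermediate
34 | 1,3-bis(benzyloxy)-5-bromo-2-{3,4,5-tris(benzyloxy)-2-[3,4,5-tris(benzyloxy)phenoxy]phenoxy}benzene (CDE bromide) | Brc1cc(OCc2ccccc2)c(Oc2cc(OCc3ccccc3)c(OCc3ccccc3)c(OCc3ccccc3)c2Oc2cc(OCc3ccccc3)c(OCc3ccccc3)c(OCc3ccccc3)c2)c(OCc2ccccc2)c1 | intermediate
35 | tridecabenzyl ether of 36 | c1ccccc1COc1cc(OCc2ccccc2)c(Oc2cc(OCc3ccccc3)cc(OCc3ccccc3)c2Oc2cc(OCc3ccccc3)c(Oc3cc(OCc4ccccc4)c(OCc4ccccc4)c(OCc4ccccc4)c3Oc3cc(OCc4ccccc4)c(OCc4ccccc4)c(OCc4ccccc4)c3)c(OCc3ccccc3)c2)c(OCc2ccccc2)c1 | intermediate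
36 | 2-[2-(4-{3,4,5-trihydroxy-2-[3,4,5-trihydroxyphenoxy]phenoxy}-3,5-dihydroxyphenoxy)-3,5-dihydroxyphenoxy]benzene-1,3,5-triol (CNP0243665.0) | Oc1cc(O)c(Oc2cc(O)cc(O)c2Oc2cc(O)c(Oc3cc(O)c(O)c(O)c3Oc3cc(O)c(O)c(O)c3)c(O)c2)c(O)c1 | target

## Step count and risk

Total: 18 steps. Longest linear sequence: 8 steps (steps 11 to 18, from 26). The carbene branch (steps 1 to 3), the ynol ether branch (steps 4 to 7) and the ring C branch (steps 9 and 10) run in parallel.

Least certain steps:

Step 8 (key step). After insertion of 19 the chromium sits on a carbon that carries an aryloxy donor, so the sequence may stall before CO is taken up, or leak into closure without CO (a five-membered ring) or into four-membered ring formation from the vinylketene. The donor-substituted carbene 9 may also lose CO so slowly that thermal decay of the ynol ether competes, and the electron-rich phenol can be oxidised during demetalation. The fallback builds ring B by substitution instead of annulation and sets out from 13. Purchased 2-bromo-4,6-difluorobenzaldehyde is treated with BnONa as in step 9 to give 2-bromo-4,6-bis(benzyloxy)benzaldehyde F1. Its bromide, activated by the ortho formyl group, is coupled with 13 (CuI, picolinic acid, K3PO4, DMSO) to give 2,4-bis(benzyloxy)-6-[2,4,6-tris(benzyloxy)phenoxy]benzaldehyde F2. Dakin oxidation (mCPBA, then K2CO3, MeOH) through the aryl formate F3 comes back to the route at 21.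

Step 3. The unmasked ethynylcarbene may oligomerise before the alcohol adds, a second molecule of alcohol may add to give the saturated acetal, or the alkene may form as a mixture of geometries. The fallback avoids the alkyne altogether and sets out from 1:
- Benzyl alcohol is added to ethyl propiolate under amine catalysis to give ethyl (E)-3-(benzyloxy)prop-2-enoate F4.
- LiOH gives (E)-3-(benzyloxy)prop-2-enoic acid F5, and (COCl)2 gives (E)-3-(benzyloxy)prop-2-enoyl chloride F6.
- Compound 1 is reduced with potassium graphite C8K to dipotassium pentacarbonylchromate F7, which is acylated by F6 to the potassium acylchromate F8 and exchanged with Me4NBr to the tetramethylammonium acylchromate F9.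
- AcBr gives the acetoxycarbene complex F10, and benzyl alcohol, as in step 2, comes back to the route at 9.

Step 14. Both partners are hindered (three ortho substituents around the new ether), so the coupling may be slow enough for loss of iodine from 30 or reaction at the bromide of 25 or 31 (oligomerisation) to take over; the formylation of 28 that precedes it (step 13) may also be sluggish next to the iodine. The fallback reverses the order of events and sets out from 25 and 28. The hindered phenol 25 is coupled with the unhindered iodide 28 (CuI, picolinic acid, K3PO4, DMSO) to give 1,3-bis(benzyloxy)-5-bromo-2-[3,4,5-tris(benzyloxy)phenoxy]benzene F11. Vilsmeier–Haack formylation then attacks ring D, its free positions being activated by three oxygens against two on ring C. Hydrolysis of the iminium dichlorophosphate F12 comes back to the route at 31.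

Step 16. At the temperature a hindered phenol needs, discrimination between the iodide of 28 and the bromide of 33 and 34 may be incomplete, leading to double arylation or oligomers, and the pentaoxygenated phenoxide may be oxidised. The fallback is a metal-free arylation, to which aryl bromides are inert, and sets out from 33. Compound 28 is oxidised with mCPBA and TsOH and combined with 1,3,5-trimethoxybenzene to give [3,4,5-tris(benzyloxy)phenyl](2,4,6-trimethoxyphenyl)iodonium tosylate F13. With t-BuOK in THF at rt this salt transfers its less electron-rich aryl group to the phenoxide of 33 and comes back to the route at 34.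

Step 17. Conversion may stay low because a large, electron-rich bromide meets a phenol flanked on both sides; the hydroquinone-type phenoxide of 21 may be oxidised at 100 °C, and 34 may lose its bromine by reduction. The fallback inverts the polarity of the ring C partner and works at room temperature; it sets out from 34. Bromine–lithium exchange (n-BuLi, THF, −78 °C), B(Oi-Pr)3 and aqueous work-up give the boronic acid F14 (the boronic acid of 34 at ring C C1). Chan–Lam–Evans coupling with 21 (Cu(OAc)2, pyridine, 4 Å molecular sieves, CH2Cl2, air, rt), a method that tolerates 2,6-disubstituted phenols, comes back to the route at 35.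

## Further compounds

F1 | step 8 | 2-bromo-4,6-bis(benzyloxy)benzaldehyde | O=Cc1c(Br)cc(OCc2ccccc2)cc1OCc1ccccc1
F2 | step 8 | 2,4-bis(benzyloxy)-6-[2,4,6-tris(benzyloxy)phenoxy]benzaldehyde | O=Cc1c(OCc2ccccc2)cc(OCc2ccccc2)cc1Oc1c(OCc2ccccc2)cc(OCc2ccccc2)cc1OCc1ccccc1
F3 | step 8 | 2,4-bis(benzyloxy)-6-[2,4,6-tris(benzyloxy)phenoxy]phenyl formate | O=COc1c(OCc2ccccc2)cc(OCc2ccccc2)cc1Oc1c(OCc2ccccc2)cc(OCc2ccccc2)cc1OCc1ccccc1
F4 | step 3 | ethyl (E)-3-(benzyloxy)prop-2-enoate | CCOC(=O)/C=C/OCc1ccccc1
F5 | step 3 | (E)-3-(benzyloxy)prop-2-enoic acid | OC(=O)/C=C/OCc1ccccc1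
F6 | step 3 | (E)-3-(benzyloxy)prop-2-enoyl chloride | ClC(=O)/C=C/OCc1ccccc1
F7 | step 3 | dipotassium pentacarbonylchromate K2Cr(CO)5 | [K+].[K+].O=C=[Cr-2](=C=O)(=C=O)(=C=O)=C=O
F8 | step 3 | potassium pentacarbonyl[(E)-3-(benzyloxy)-1-oxidoprop-2-en-1-ylidene]chromate | [K+].[O-]C(/C=C/OCc1ccccc1)=[Cr](=C=O)(=C=O)(=C=O)(=C=O)=C=O
F9 | step 3 | tetramethylammonium pentacarbonyl[(E)-3-(benzyloxy)-1-oxidoprop-2-en-1-ylidene]chromate | C[N+](C)(C)C.[O-]C(/C=C/OCc1ccccc1)=[Cr](=C=O)(=C=O)(=C=O)(=C=O)=C=O
F10 | step 3 | pentacarbonyl[(E)-1-acetoxy-3-(benzyloxy)prop-2-en-1-ylidene]chromium | CC(=O)OC(/C=C/OCc1ccccc1)=[Cr](=C=O)(=C=O)(=C=O)(=C=O)=C=O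
F11 | step 14 | 1,3-bis(benzyloxy)-5-bromo-2-[3,4,5-tris(benzyloxy)phenoxy]benzene | Brc1cc(OCc2ccccc2)c(Oc2cc(OCc3ccccc3)c(OCc3ccccc3)c(OCc3ccccc3)c2)c(OCc2ccccc2)c1
F12 | step 14 | N-({2,3,4-tris(benzyloxy)-6-[4-bromo-2,6-bis(benzyloxy)phenoxy]phenyl}methylidene)-N-methylmethanaminium dichlorophosphate | C[N+](C)=Cc1c(Oc2c(OCc3ccccc3)cc(Br)cc2OCc2ccccc2)cc(OCc2ccccc2)c(OCc2ccccc2)c1OCc1ccccc1.[O-]P(=O)(Cl)Cl
F13 | step 16 | [3,4,5-tris(benzyloxy)phenyl](2,4,6-trimethoxyphenyl)iodonium 4-methylbenzenesulfonate | COc1cc(OC)c([I+]c2cc(OCc3ccccc3)c(OCc3ccccc3)c(OCc3ccccc3)c2)c(OC)c1.Cc1ccc(S(=O)(=O)[O-])cc1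
F14 | step 17 | (3,5-bis(benzyloxy)-4-{3,4,5-tris(benzyloxy)-2-[3,4,5-tris(benzyloxy)phenoxy]phenoxy}phenyl)boronic acid | OB(O)c1cc(OCc2ccccc2)c(Oc2cc(OCc3ccccc3)c(OCc3ccccc3)c(OCc3ccccc3)c2Oc2cc(OCc3ccccc3)c(OCc3ccccc3)c(OCc3ccccc3)c2)c(OCc2ccccc2)c1
A1 | alternative 1 | undecamethyl ether of the pentamer lacking the oxygens at ring A C4 and ring B C5 | COc1cccc(OC)c1Oc1cccc(OC)c1Oc1cc(OC)c(Oc2cc(OC)c(OC)c(OC)c2Oc2cc(OC)c(OC)c(OC)c2)c(OC)c1
A2 | alternative 1 | undecamethyl ether of the target with the ring A C4 and ring B C5 hydroxyls free | COc1cc(O)cc(OC)c1Oc1cc(O)cc(OC)c1Oc1cc(OC)c(Oc2cc(OC)c(OC)c(OC)c2Oc2cc(OC)c(OC)c(OC)c2)c(OC)c1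
A3 | alternative 2 | 4-{3,4,5-tris(benzyloxy)-2-[3,4,5-tris(benzyloxy)phenoxy]phenoxy}-3-(triisopropylsiloxy)cyclobut-2-en-1-one (racemic) | O=C1C=C(O[Si](C(C)C)(C(C)C)C(C)C)C1Oc1cc(OCc2ccccc2)c(OCc2ccccc2)c(OCc2ccccc2)c1Oc1cc(OCc2ccccc2)c(OCc2ccccc2)c(OCc2ccccc2)c1
A4 | alternative 2 | ethynyl 2,4-bis(benzyloxy)-6-[2,4,6-tris(benzyloxy)phenoxy]phenyl ether | C#COc1c(OCc2ccccc2)cc(OCc2ccccc2)cc1Oc1c(OCc2ccccc2)cc(OCc2ccccc2)cc1OCc1ccccc1
A5 | alternative 2 | protected pentamer with ring C C3 hydroxyl free and C5 triisopropylsilyl ether | Oc1cc(Oc2c(OCc3ccccc3)cc(OCc3ccccc3)cc2Oc2c(OCc3ccccc3)cc(OCc3ccccc3)cc2OCc2ccccc2)cc(O[Si](C(C)C)(C(C)C)C(C)C)c1Oc1cc(OCc2ccccc2)c(OCc2ccccc2)c(OCc2ccccc2)c1Oc1cc(OCc2ccccc2)c(OCc2ccccc2)c(OCc2ccccc2)c1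
A6 | alternative 3 | 2,3-bis(benzyloxy)-4-(methoxymethoxy)-4-[(E)-2-{2,6-bis(benzyloxy)-4-(triisopropylsiloxy)phenoxy}ethenyl]cyclobut-2-en-1-one (racemic) | O=C1C(OCc2ccccc2)=C(OCc2ccccc2)C1(OCOC)/C=C/Oc1c(OCc2ccccc2)cc(O[Si](C(C)C)(C(C)C)C(C)C)cc1OCc1ccccc1
A7 | alternative 3 | CD diaryl ether with ring D C6 hydroxyl free, C3 methoxymethyl ether and ring C C1 triisopropylsilyl ether | Oc1c(OCc2ccccc2)c(OCc2ccccc2)c(OCOC)cc1Oc1c(OCc2ccccc2)cc(O[Si](C(C)C)(C(C)C)C(C)C)cc1OCc1ccccc1
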